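(The data are calculated with made-up constants.)

The free catalyst is a worker on piecework, and what you want from these flasks is how much it has finished when the clock stops.

| flask | starting material | partner | free catalyst | remark | time |
|---|---|---|---|---|---|
| birch | 0.075 M | 0.15 M | 0.50 mM | run made earlier |  |
| maple | 0.025 M | 0.15 M | 0.50 mM | run made earlier |  |
| autumn | 0.050 M | 0.300 M | 0.15 mM |  | 25 min |
| winter | 0.050 M | 0.150 M | 0.50 mM |  | 25 min |

| run | time / min | target / % | starting material / % |
|---|---|---|---|
| birch | 1.33 | 2.4 | 97.3 |
| birch | 3.00 | 5.0 | 94.5 |
| birch | 6.00 | 9.5 | 89.5 |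
| birch | 15.0 | 21.3 | 78.0 |
| maple | 1.33 | 4.7 | 94.2 |
| maple | 3.00 | 10.3 | 88.4 |
| maple | 6.00 | 20.2 | 79.3 |
| maple | 15.0 | 44.3 | 55.0 |

(each reading ± 0.3 percentage points)

- the flask that ends with the higher amount of target, in percent of the starting material charged, or "neither" when 2 percentage points or less lies between them (autumn / winter / neither)
- final target, as a percentage of the starting material charged, in autumn
- final target, as a percentage of the starting material charged, in winter

- no earlier run changes the charge of free catalyst; that part of a forecast is a guess

By the last readings, at 15.0 min, the birch run gives 2.13 min⁻¹ and the maple run 1.48 min⁻¹. Winter's charge of starting material lies midway between theirs, so my reckoning for winter starts from 1.80 min⁻¹: the mean turnover rate, or turnover frequency, which is target made per minute per catalyst charged, from the start to the reading.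

Now take my own two extreme versions of autumn, both guessing that the rate goes with the catalyst charged. If the partner counts for nothing, autumn makes 13.5%. If the partner counts in full proportion, it makes 27.0%. I expect something between, since in these two runs a ratio of 3.00 in starting material buys a ratio of just 1.44 in turnover rate, so I take the middle, 20.3%.

At that rate I reckon winter at 45.1%. Go round once more: with that much made, I put winter's mean starting material at 38.7 mM, against 67.0 mM in birch and 19.5 mM in maple. The straight line between those runs then gives 1.74 min⁻¹, so I reckon winter at 43.5%. That is more than autumn's upper extreme, so I say winter.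

The forecast also says winter, with 44% for winter and 32% for autumn, which is above my upper extreme. On autumn it warns: “Autumn is a guess, because neither catalyst nor partner level was truly varied.”

The flasks give winter: autumn 18.9%, winter 43.2%.

    starting material + free catalyst ⇌ catalyst intermediate A (K = 38.0 M⁻¹, k = 308 M⁻¹ min⁻¹)
    partner + catalyst intermediate A → catalyst intermediate B (k = 64.4 M⁻¹ min⁻¹)
    catalyst intermediate B ⇌ by-product + catalyst intermediate C (K = 0.0382 M, k = 75.2 min⁻¹)
    catalyst intermediate C → free catalyst + target (k = 6.36 min⁻¹)
    2 catalyst intermediate C ⇌ resting dimer (K = 5200 M⁻¹, k = 88.8 M⁻¹ min⁻¹)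
    2 partner → homo dimer (k = 0.0467 M⁻¹ min⁻¹)

Autumn's mean turnover rate reads 2.53 min⁻¹, which is 1.41 times 1.80 min⁻¹ and so inside the extremes. Winter's reads 1.73 min⁻¹. Carry autumn's rate to its neighbour, the same flask with 6.0 × 10⁻⁴ M of free catalyst, and you reckon 75.8% of target. That neighbour ends at 56.5%, with 43% of the starting material left, and its mean turnover rate reads 1.88 min⁻¹.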